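**Retrosynthetic overview**

- The route rests on one feature: C4 of the lactone ring (ring B) is the only stereocentre, and its bond C4–C1'' to the 4-hydroxyphenyl ring (ring D) lies β to the lactone carbonyl C2. Ring D can therefore be added last to C4 of a flat, achiral C3=C4 coumarin that already holds the C5 methyl and the C6 pyranone (ring C).
- Target 17 ⇐ bis-silyl ether 16 ⇐ coumarin 14 + arylboronic acid 15, by rhodium-catalysed asymmetric 1,4-arylation (C4–C1'' formed, C4 set, no ring closed).
- 14 ⇐ E-cinnamate 12 by lactonisation (O1–C2, ring B) ⇐ aryl bromide 9 + methyl acrylate by Heck coupling (C4–C4a).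
- 9 ⇐ aldehyde 3: the aldehyde carbon becomes C6' of ring C by dianion aldol, oxidation, cyclisation and O-methylation; 3 ⇐ 2,4-dihydroxy-6-methylbenzaldehyde 1 by bromination and MOM protection.
- Ring order: ring A is bought with 1, ring C closes in step 5, ring B closes as the coumarin in step 9, ring D is attached in step 11.

Key step: step 11

Assumption: (R)-SEGPHOS is taken to send the aryl group to the same face of C4 as it does with unhindered coumarins, which corresponds to the (4R) product; if the peri methyl reversed the sense, (S)-SEGPHOS would be used with no other change.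

**Route**

Step 1
Reactants: 1 2,4-dihydroxy-6-methylbenzaldehyde
Product: 2 3-bromo-4,6-dihydroxy-2-methylbenzaldehyde
Conditions: NBS (1.0 equiv), MeCN, −20 → 0 °C
Reagents that add atoms: N-bromosuccinimide, O=C1CCC(=O)N1Br
Why: Electrophilic aromatic bromination should take place at the ring carbon between the methyl and the 4-hydroxyl, which is ortho to one hydroxyl and para to the chelated one and is the usual halogenation site of this aldehyde, while one equivalent of NBS at low temperature limits dibromination.

Step 2
Reactants: 2 3-bromo-4,6-dihydroxy-2-methylbenzaldehyde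
Product: 3 3-bromo-4,6-bis(methoxymethoxy)-2-methylbenzaldehyde
Conditions: NaH (2.5 equiv), MOMCl (2.5 equiv), DMF, 0 °C → rt
Reagents that add atoms: chloromethyl methyl ether, COCCl
Why: O-Alkylation of both phenoxides (the chelated one needs full deprotonation by NaH) gives MOM acetals that tolerate the enolate, amine base and palladium of the later steps and are removed by mild acid.

Step 3
Reactants: 3 3-bromo-4,6-bis(methoxymethoxy)-2-methylbenzaldehyde; 4 methyl acetoacetate
Product: 6 methyl 5-[3-bromo-4,6-bis(methoxymethoxy)-2-methylphenyl]-5-hydroxy-3-oxopentanoate (racemic), via dilithium dianion of methyl acetoacetate 5 (not isolated)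
Conditions: 4 (1.5 equiv), LiN(i-Pr)2 (LDA, 3.1 equiv), THF, 0 °C; then 3, −78 °C; AcOH quench at −78 °C
Reagents that add atoms: none
Why: Aldol addition of the acetoacetate dianion through its terminal carbon to the aldehyde is far faster at −78 °C than any reaction at the aryl bromide or the acetals, and the racemic carbinol centre is removed in step 4.

Step 4
Reactants: 6 methyl 5-[3-bromo-4,6-bis(methoxymethoxy)-2-methylphenyl]-5-hydroxy-3-oxopentanoate
Product: 7 methyl 5-[3-bromo-4,6-bis(methoxymethoxy)-2-methylphenyl]-3,5-dioxopentanoate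
Conditions: IBX (2-iodoxybenzoic acid, 3 equiv), EtOAc, 75 °C
Reagents that add atoms: none
Why: IBX oxidation of a benzylic β-hydroxy ketone to the 1,3-diketone is a standard conversion that should stop at the 3,5-dioxo ester without oxidising the active methylene groups.

Step 5
Reactants: 7 methyl 5-[3-bromo-4,6-bis(methoxymethoxy)-2-methylphenyl]-3,5-dioxopentanoate
Product: 8 6-[3-bromo-4,6-bis(methoxymethoxy)-2-methylphenyl]-4-hydroxy-2H-pyran-2-one
Conditions: DBU (1.5 equiv), toluene, 60 °C; cold aqueous citric acid work-up
Reagents that add atoms: none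
Why: Base-mediated lactonisation of a 3,5-dioxo ester closes ring C, since the enolate oxygen of the aryl ketone attacks the ester carbonyl (6-exo-trig acyl substitution, methanol lost) and the product rests as the stabilised 4-hydroxy-2-pyranone.

Step 6
Reactants: 8 6-[3-bromo-4,6-bis(methoxymethoxy)-2-methylphenyl]-4-hydroxy-2H-pyran-2-one
Product: 9 6-[3-bromo-4,6-bis(methoxymethoxy)-2-methylphenyl]-4-methoxy-2H-pyran-2-one
Conditions: Me2SO4 (1.5 equiv), K2CO3, acetone, reflux
Reagents that add atoms: dimethyl sulfate, COS(=O)(=O)OC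
Why: O-Methylation of the vinylogous acid with dimethyl sulfate and K2CO3 in acetone is the usual entry to 4-methoxy-2-pyranones and favours this isomer over the 2-methoxy-4-pyranone.

Step 7
Reactants: 9 6-[3-bromo-4,6-bis(methoxymethoxy)-2-methylphenyl]-4-methoxy-2H-pyran-2-one; 10 methyl acrylate
Product: 11 methyl (E)-3-[2,4-bis(methoxymethoxy)-5-(4-methoxy-2-oxo-2H-pyran-6-yl)-6-methylphenyl]prop-2-enoate
Conditions: 10 (3 equiv), Pd2(dba)3 (2.5 mol%), [HP(t-Bu)3]BF4 (10 mol%), Cy2NMe (1.5 equiv), 1,4-dioxane, 90 °C
Reagents that add atoms: none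
Why: In this Heck reaction the bulky, electron-rich P(t-Bu)3 lets zerovalent palladium insert into the di-ortho-substituted, electron-rich aryl bromide, syn insertion of the acrylate and syn β-hydride elimination give the E-cinnamate, and ring C offers no unsubstituted alkene to compete.

Step 8
Reactants: 11 methyl (E)-3-[2,4-bis(methoxymethoxy)-5-(4-methoxy-2-oxo-2H-pyran-6-yl)-6-methylphenyl]prop-2-enoate
Product: 12 methyl (E)-3-[2,4-dihydroxy-5-(4-methoxy-2-oxo-2H-pyran-6-yl)-6-methylphenyl]prop-2-enoate
Conditions: 2 M HCl, MeOH/THF, 40 °C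
Reagents that add atoms: none
Why: Acid-catalysed acetal exchange with methanol removes both MOM groups as dimethoxymethane and should leave the methyl ester, the vinylogous ester of ring C and the E-alkene unchanged.

Step 9
Reactants: 12 methyl (E)-3-[2,4-dihydroxy-5-(4-methoxy-2-oxo-2H-pyran-6-yl)-6-methylphenyl]prop-2-enoate
Product: 13 7-hydroxy-6-(4-methoxy-2-oxo-2H-pyran-6-yl)-5-methyl-2H-chromen-2-one
Conditions: n-Bu3P (20 mol%), MeOH, 70 °C, argon
Reagents that add atoms: none
Why: This is the known nucleophilic phosphine-catalysed cyclisation of E-2-hydroxycinnamates to coumarins, in which reversible addition of Bu3P to the β-carbon frees rotation, the phenol ortho to the side chain acylates (6-exo-trig, methanol lost) and loss of the phosphine restores C3=C4 in ring B; the second hydroxyl cannot reach the ester.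

Step 10
Reactants: 13 7-hydroxy-6-(4-methoxy-2-oxo-2H-pyran-6-yl)-5-methyl-2H-chromen-2-one
Product: 14 7-(tert-butyldimethylsilyloxy)-6-(4-methoxy-2-oxo-2H-pyran-6-yl)-5-methyl-2H-chromen-2-one
Conditions: TBSCl (1.3 equiv), imidazole, DMF, rt
Reagents that add atoms: tert-butyldimethylsilyl chloride, CC(C)(C)[Si](C)(C)Cl
Why: Silylation of the only free phenol masks the acidic hydroxyl as an ether that should survive the neutral aqueous medium of step 11 and leave with fluoride.

Step 11
Reactants: 14 7-(tert-butyldimethylsilyloxy)-6-(4-methoxy-2-oxo-2H-pyran-6-yl)-5-methyl-2H-chromen-2-one; 15 4-(tert-butyldimethylsilyloxy)phenylboronic acid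
Product: 16 (4R)-7-(tert-butyldimethylsilyloxy)-4-[4-(tert-butyldimethylsilyloxy)phenyl]-6-(4-methoxy-2-oxo-2H-pyran-6-yl)-5-methylchroman-2-one
Conditions: Rh(acac)(C2H4)2 (5 mol%), (R)-SEGPHOS (5.5 mol%), 15 (5 equiv, in portions), 1,4-dioxane/H2O 10:1, 60 °C
Reagents that add atoms: none
Why: In aqueous dioxane the precatalyst and ligand give the monovalent rhodium hydroxo complex Rh(OH)[(R)-SEGPHOS], which transmetalates with 15; the aryl–rhodium bond then adds across C3=C4 with the aryl group going to C4, and water protonates the resulting oxa-allyl rhodium enolate at C3 and regenerates the hydroxo complex. The closest known reaction is the Hayashi–Miyaura asymmetric 1,4-addition of arylboronic acids to coumarins, which gives 4-arylchroman-2-ones; the present substrate is a more crowded member of that class because of the peri C5 methyl. No ring is closed: the step forms only the C4–C1'' bond. The new stereocentre C4 is controlled by the chiral bisphosphine, whose aryl groups expose one face of the planar coumarin to the rhodium-bound aryl group, and (R)-SEGPHOS is expected to give the 4R configuration. The step also needs chemoselectivity for ring B over ring C, which the substrate secures because the electrophilic carbons C4' and C6' of the pyranone are both fully substituted and C4' carries a methoxy donor, so coumarin C4 is the only open β-position. Excess boronic acid added in portions should offset competing protodeboronation while insertion at the hindered C4 proceeds.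

Step 12
Reactants: 16 (4R)-7-(tert-butyldimethylsilyloxy)-4-[4-(tert-butyldimethylsilyloxy)phenyl]-6-(4-methoxy-2-oxo-2H-pyran-6-yl)-5-methylchroman-2-one
Product: 17 (4R)-7-hydroxy-4-(4-hydroxyphenyl)-6-(4-methoxy-2-oxo-2H-pyran-6-yl)-5-methylchroman-2-one
Conditions: Bu4NF (2.5 equiv), AcOH (2.5 equiv), THF, 0 °C
Reagents that add atoms: none
Why: Fluoride cleaves both aryl silyl ethers through Si–F bond formation, and the acetic acid buffer protonates the phenoxides at once so that neither the dihydrocoumarin lactone nor the pyranone should open; C4 is not enolisable and keeps its configuration.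

**Compound list**

1 | 2,4-dihydroxy-6-methylbenzaldehyde | Cc1cc(O)cc(O)c1C=O | starting material
2 | 3-bromo-4,6-dihydroxy-2-methylbenzaldehyde | Cc1c(Br)c(O)cc(O)c1C=O | intermediate
3 | 3-bromo-4,6-bis(methoxymethoxy)-2-methylbenzaldehyde | Cc1c(Br)c(OCOC)cc(OCOC)c1C=O | intermediate
4 | methyl acetoacetate | COC(=O)CC(C)=O | starting material
5 | dilithium dianion of methyl acetoacetate | [Li+].[Li+].COC([O-])=CC([O-])=C | intermediate
6 | methyl 5-[3-bromo-4,6-bis(methoxymethoxy)-2-methylphenyl]-5-hydroxy-3-oxopentanoate (racemic) | COC(=O)CC(=O)CC(O)c1c(C)c(Br)c(OCOC)cc1OCOC | intermediate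
7 | methyl 5-[3-bromo-4,6-bis(methoxymethoxy)-2-methylphenyl]-3,5-dioxopentanoate | COC(=O)CC(=O)CC(=O)c1c(C)c(Br)c(OCOC)cc1OCOC | intermediate
8 | 6-[3-bromo-4,6-bis(methoxymethoxy)-2-methylphenyl]-4-hydroxy-2H-pyran-2-one | O=c1cc(O)cc(-c2c(C)c(Br)c(OCOC)cc2OCOC)o1 | intermediate
9 | 6-[3-bromo-4,6-bis(methoxymethoxy)-2-methylphenyl]-4-methoxy-2H-pyran-2-one | COc1cc(-c2c(C)c(Br)c(OCOC)cc2OCOC)oc(=O)c1 | intermediate
10 | methyl acrylate | C=CC(=O)OC | starting material
11 | methyl (E)-3-[2,4-bis(methoxymethoxy)-5-(4-methoxy-2-oxo-2H-pyran-6-yl)-6-methylphenyl]prop-2-enoate | COC(=O)/C=C/c1c(C)c(-c2cc(OC)cc(=O)o2)c(OCOC)cc1OCOC | intermediate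
12 | methyl (E)-3-[2,4-dihydroxy-5-(4-methoxy-2-oxo-2H-pyran-6-yl)-6-methylphenyl]prop-2-enoate | COC(=O)/C=C/c1c(C)c(-c2cc(OC)cc(=O)o2)c(O)cc1O | intermediate
13 | 7-hydroxy-6-(4-methoxy-2-oxo-2H-pyran-6-yl)-5-methyl-2H-chromen-2-one | COc1cc(-c2c(O)cc3oc(=O)ccc3c2C)oc(=O)c1 | intermediate
14 | 7-(tert-butyldimethylsilyloxy)-6-(4-methoxy-2-oxo-2H-pyran-6-yl)-5-methyl-2H-chromen-2-one | COc1cc(-c2c(O[Si](C)(C)C(C)(C)C)cc3oc(=O)ccc3c2C)oc(=O)c1 | intermediate
15 | 4-(tert-butyldimethylsilyloxy)phenylboronic acid | CC(C)(C)[Si](C)(C)Oc1ccc(B(O)O)cc1 | starting material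
16 | (4R)-7-(tert-butyldimethylsilyloxy)-4-[4-(tert-butyldimethylsilyloxy)phenyl]-6-(4-methoxy-2-oxo-2H-pyran-6-yl)-5-methylchroman-2-one | COc1cc(-c2c(O[Si](C)(C)C(C)(C)C)cc3c(c2C)[C@@H](c2ccc(O[Si](C)(C)C(C)(C)C)cc2)CC(=O)O3)oc(=O)c1 | intermediate
17 | (4R)-7-hydroxy-4-(4-hydroxyphenyl)-6-(4-methoxy-2-oxo-2H-pyran-6-yl)-5-methylchroman-2-one | COc1cc(-c2c(O)cc3c(c2C)[C@@H](c2ccc(O)cc2)CC(=O)O3)oc(=O)c1 | target

**Step count**

Total step count: 12. Longest linear sequence: 12 steps (1 → 17).

**Steps most likely to fail**

Step 11 (key step). Insertion of the aryl–rhodium bond at C4 next to the peri C5 methyl may be slower than hydrolytic loss of the aryl group from boron or rhodium, so that the coumarin is returned, or the crowded substrate may erode the face selectivity. The fallback separates bond formation from stereocontrol and sets out from 14 and 15. An oxidative Heck reaction (Pd(OAc)2, 1,10-phenanthroline, O2, DMF, 80 °C) would transfer the aryl group from divalent palladium to C4 in a non-aqueous medium, and β-hydride elimination would restore C3=C4. This would give the 4-arylcoumarin 7-(tert-butyldimethylsilyloxy)-4-[4-(tert-butyldimethylsilyloxy)phenyl]-6-(4-methoxy-2-oxo-2H-pyran-6-yl)-5-methyl-2H-chromen-2-one F1. A known asymmetric CuH conjugate reduction of 4-arylcoumarins (Cu(OAc)2, DTBM-SEGPHOS in the enantiomer that gives 4R, (EtO)2MeSiH, t-BuOH, toluene) would then deliver the small hydride to C4 from one face. The fallback comes back to the route at 16.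

Step 7. Oxidative addition to the bromide flanked by a methyl and a MOM ether, and above all alkene insertion at the resulting crowded aryl–palladium centre, may be slow, so that hydrodebromination and acrylate oligomerisation take over. The fallback replaces carbopalladation by transmetalation. Setting out from 9, a Suzuki–Miyaura coupling with commercial methyl (E)-3-(4,4,5,5-tetramethyl-1,3,2-dioxaborolan-2-yl)prop-2-enoate (Pd(OAc)2, SPhos, K3PO4, toluene/H2O, 80 °C) would bring in the complete E-acrylate unit with retention of geometry. It comes back to the route at 11 and makes no new compound (F0).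

Step 9. The phosphine may add too slowly to the β-carbon, which sits between two ortho substituents, so that the E-ester never reaches a geometry able to lactonise and is recovered. The fallback removes the geometric requirement and restores the alkene afterwards; it sets out from 12. Hydrogenation of the cinnamate double bond (H2 1 atm, Pd/C, EtOAc, stopped after one equivalent; the pyranone is far slower) would give methyl 3-[2,4-dihydroxy-5-(4-methoxy-2-oxo-2H-pyran-6-yl)-6-methylphenyl]propanoate F2. Acid-catalysed lactonisation (TsOH cat., toluene, 80 °C) would give 7-hydroxy-6-(4-methoxy-2-oxo-2H-pyran-6-yl)-5-methylchroman-2-one F3. Silylation (TBSCl, imidazole, DMF) would give 7-(tert-butyldimethylsilyloxy)-6-(4-methoxy-2-oxo-2H-pyran-6-yl)-5-methylchroman-2-one F4. Dehydrogenation with DDQ (1,4-dioxane, reflux) by hydride abstraction from C4, which the ring oxygens at C7 and C8a assist, would restore C3=C4. The fallback comes back to the route at 14.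

**Further compounds**

F1 | step 11 | 7-(tert-butyldimethylsilyloxy)-4-[4-(tert-butyldimethylsilyloxy)phenyl]-6-(4-methoxy-2-oxo-2H-pyran-6-yl)-5-methyl-2H-chromen-2-one | COc1cc(-c2c(O[Si](C)(C)C(C)(C)C)cc3oc(=O)cc(-c4ccc(O[Si](C)(C)C(C)(C)C)cc4)c3c2C)oc(=O)c1
F0 | step 7 | none | none
F2 | step 9 | methyl 3-[2,4-dihydroxy-5-(4-methoxy-2-oxo-2H-pyran-6-yl)-6-methylphenyl]propanoate | COC(=O)CCc1c(C)c(-c2cc(OC)cc(=O)o2)c(O)cc1O
F3 | step 9 | 7-hydroxy-6-(4-methoxy-2-oxo-2H-pyran-6-yl)-5-methylchroman-2-one | COc1cc(-c2c(O)cc3c(c2C)CCC(=O)O3)oc(=O)c1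
F4 | step 9 | 7-(tert-butyldimethylsilyloxy)-6-(4-methoxy-2-oxo-2H-pyran-6-yl)-5-methylchroman-2-one | COc1cc(-c2c(O[Si](C)(C)C(C)(C)C)cc3c(c2C)CCC(=O)O3)oc(=O)c1
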